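- I started from the product Q and turned the question round: what had to be true for X, not Q, to lead at the end of amber and of red?

| flask | X | L | Z | remark | time |
|---|---|---|---|---|---|
| summer | 0.54 M | 0.88 M | 64 mM (held) | run made earlier |  |
| dusk | 1.2 M | 0.88 M | 64 mM (held) | run made earlier |  |
| amber | 0.80 M | 0.880 M | 64 mM (held) |  | 12 h |
| red | 0.80 M | 0.880 M | 64 mM (held) |  | 8.0 h |

| run | time / h | Q / % | J / % | X / % | G / % |
|---|---|---|---|---|---|
| summer | 0.417 | 0.7 | 0.5 | 94.7 | 5.3 |
| summer | 0.667 | 2.8 | 2.2 | 91.3 | 6.7 |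
| summer | 0.833 | 4.8 | 1.4 | 89.4 | 5.5 |
| summer | 1.33 | 7.2 | 1.8 | 84.4 | 7.9 |
| summer | 2.00 | 12.7 | 3.0 | 75.5 | 8.8 |
| summer | 3.00 | 20.6 | 6.0 | 65.0 | 6.7 |
| summer | 5.00 | 31.5 | 12.9 | 49.3 | 5.0 |
| dusk | 0.417 | 0 | 0.1 | 94.3 | 5.9 |
| dusk | 0.667 | 1.4 | 1.1 | 92.5 | 5.7 |
| dusk | 0.833 | 3.0 | 0 | 89.2 | 6.9 |
| dusk | 1.33 | 5.4 | 2.3 | 81.8 | 9.9 |
| dusk | 2.00 | 14.0 | 3.3 | 75.6 | 8.8 |
| dusk | 3.00 | 22.3 | 6.1 | 63.9 | 7.0 |
| dusk | 5.00 | 34.3 | 9.9 | 50.3 | 5.8 |

(readings scatter by 1 percentage point)

- L is a solid; its amount is given per volume of the solution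
- at the start none of L is in solution
- at the start none of Z is in solution

* which of these there is most of at the end, counted by the X in it, amber (Q / X / G / J)
* which of these there is most of at the end, counted by the X in it, red (Q / X / G / J)
* how much there is at the end of the one of these that leads, in percent of the X charged: amber
* how much there is at the end of the one of these that leads, in percent of the X charged: red

- Summer and dusk, charged with 0.54 M and 1.2 M of X, kept 49.3% and 50.3% of it after 5.00 h, so I read the loss of X as first order with a constant of 0.139 h⁻¹, which is one power of ten of X per 16.5 h.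
- At that reading, pooled over both runs, Q made up 74.3% of Q and J together, its selectivity, and G held 5.40%; Q stays ahead of J while that share exceeds 0.5.
- Holding the share and G fixed, I found that Q equals X once X has fallen to 40.3%, which is 0.395 of a power of ten, reached at 6.51 h; this I called the crossover time, the time before which X leads Q and after which Q leads X.
- By this reckoning amber, at 12 h, had gone 0.727 of a power of ten and red, at 8.0 h, 0.485, so both lay past the crossover, red by 1.49 h.
- I therefore committed to Q in both, with 56.3% in amber and 45.9% in red.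
- The forecast gave Q at 58% for amber and Q at 47% for red, above my figures: “Q leads in both”.
- Amber ended with Q at 53.3%, X at 18.9% and J at 26.4%; red ended with Q at 44.9%, X at 32.9% and J at 19.2%.

    E + G → Q (k = 15.7 M⁻¹ h⁻¹)
    D + G → J (k = 3.54 M⁻¹ h⁻¹)
    L ⇌ D, rate k3*(cs3 - [D]) while solid is left; crystals form when [D] > cs3 (solubility = 0.540 M, k = 0.107 h⁻¹)
    X → G (k = 0.139 h⁻¹)
    Z ⇌ E, rate k5*(csat - [E]) (kL = 12.2 h⁻¹)

- In red the half-life of X by its passing into G was 5.0 h, shorter than the crossover time of 6.51 h, and the crossover time was shorter than the 8.0 h red ran. Read at 2.0 h, earlier than the crossover time, the same flask as red had X in the lead at 75.7%, with Q at 12.6%.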